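**Retrosynthetic overview**

1. The C-4 tertiary alcohol comes from a C-4 ketone and a methyl nucleophile. The E exocyclic alkene comes from reductive 1,3-transposition of an allylic alcohol that joins a hydrindane C-3 aldehyde to a ring A alkenyl triflate.
2. Ring A comes from a bromonium-induced 6-endo cyclisation of a prenylated acetoacetate and is then resolved. The C-7 bromide of the hydrindane comes from hydrogen-atom-transfer hydrogenation of a C-7 vinyl bromide, itself made from a C-7 ketone.
3. The five-membered ring is closed between C-2 and C-3 by metathesis of two arms that the key step puts on a purchased six-membered ring in one operation (C-1 to C-7a and C-3 to C-3a).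
4. Enabling feature: with the CHBr carbon C-7 written as a ketone, the angular-methyl carbon C-7a and the ring-fusion carbon C-3a are the α- and β-carbons of a 2-methylcyclohex-2-enone. The trans ring fusion is the anti outcome of conjugate addition followed by enolate alkylation, and the oxygen at C-4 steers the facial course.
5. Ring order: six-membered ring of the hydrindane (from compound 1), five-membered ring (steps 6 and 7), ring A separately (step 13), union in step 18.

Key step: step 6

Remark: hydrindane locants follow the target throughout (C-3 side-chain carbon, C-3a ring-fusion CH, C-4 carbinol carbon, C-7 CHBr, C-7a angular-methyl carbon); primed ring A locants are also those of the target (C-1′ alkylidene carbon, C-2′ the CH2 next to the gem-dimethyl carbon C-3′, C-4′ CHBr, C-6′ the other flanking CH2).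
Remark: compounds 1, 7, 8, 19 and 20, both enantiomers of N,S-dimethyl-S-phenylsulfoximine, the CBS catalyst and Et2SBr·SbCl5Br are taken as commercially available.
Remark: ring A is made as a racemate and resolved, because no closely precedented enantioselective route to this lone neopentyl bromide is available.

**Route**

Step 1
Reactants: 1 1,4-dioxaspiro[4.5]dec-6-en-8-one
Product: 2 (S)-1,4-dioxaspiro[4.5]dec-6-en-8-ol
Conditions: (R)-2-methyl-CBS-oxazaborolidine (10 mol%), BH3·SMe2, THF, −30 °C
Reagents that add atoms: none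
Why: Corey–Bakshi–Shibata reduction, in which the alkene arm of the enone acts as the large group, so the (R)-catalyst should deliver hydride to give the (S)-allylic alcohol.

Step 2
Reactants: 2 (S)-1,4-dioxaspiro[4.5]dec-6-en-8-ol
Product: 3 (S)-8-(tert-butyldimethylsilyloxy)-1,4-dioxaspiro[4.5]dec-6-ene
Conditions: TBSCl, imidazole, DMF, 23 °C
Reagents that add atoms: tert-butyldimethylsilyl chloride, C[Si](C)(Cl)C(C)(C)C
Why: Standard silylation of a secondary alcohol; the stereocentre is not touched.

Step 3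
Reactants: 3 (S)-8-(tert-butyldimethylsilyloxy)-1,4-dioxaspiro[4.5]dec-6-ene
Product: 4 (S)-4-(tert-butyldimethylsilyloxy)cyclohex-2-en-1-one
Conditions: PPTS (cat.), acetone/H2O, 50 °C
Reagents that add atoms: water, O
Why: Mild acid hydrolysis of the allylic ketal should unveil the enone carbonyl next to the alkene while the secondary silyl ether survives.

Step 4
Reactants: 4 (S)-4-(tert-butyldimethylsilyloxy)cyclohex-2-en-1-one
Product: 5 (S)-4-(tert-butyldimethylsilyloxy)-2-iodocyclohex-2-en-1-one
Conditions: I2, pyridine, CH2Cl2, 0 to 23 °C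
Reagents that add atoms: iodine, II
Why: α-Iodination of a cyclic enone by pyridine conjugate addition, iodination of the enolate and elimination.

Step 5
Reactants: 5 (S)-4-(tert-butyldimethylsilyloxy)-2-iodocyclohex-2-en-1-one
Product: 6 (S)-4-(tert-butyldimethylsilyloxy)-2-methylcyclohex-2-en-1-one
Conditions: MeZnCl (THF solution), Pd(PPh3)4 (5 mol%), THF, 23 °C
Reagents that add atoms: methylzinc chloride, C[Zn]Cl
Why: Negishi coupling of an α-iodoenone; the organozinc reagent does not add to the enone and the γ-stereocentre is remote from the reacting carbon.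

Step 6
Reactants: 6 (S)-4-(tert-butyldimethylsilyloxy)-2-methylcyclohex-2-en-1-one; 7 2-bromo-3,3-diethoxyprop-1-ene; 8 allyl bromide
Product: 12 (2S,3S,4S)-2-allyl-4-(tert-butyldimethylsilyloxy)-3-(3,3-diethoxyprop-1-en-2-yl)-2-methylcyclohexan-1-one, via alkenyllithium 9 (not isolated), via cuprate 10 (not isolated), via lithium enolate 11 (not isolated)
Conditions: 7, t-BuLi (2 equiv per 7), Et2O, −78 °C; CuI (copper iodide, 0.5 equiv per 7), −78 to −40 °C; 6, −78 to −40 °C; then DMPU, 8, −40 to 0 °C
Reagents that add atoms: none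
Why: Tandem conjugate addition and enolate alkylation (three-component vicinal difunctionalisation of a 2-methylcyclohex-2-enone): the soft alkenyl cuprate 10 should add 1,4 to the β-carbon of 6 (future C-3a, forming C-3 to C-3a), and the regiodefined lithium enolate 11 should be C-allylated by 8 at the methyl-bearing α-carbon (future C-7a, forming C-1 to C-7a and the quaternary centre). The closest known reaction type is cuprate addition with α-allylation of 2-methylcyclohexenones such as carvone, including alkenyl cuprates and 4-silyloxy enones. The step closes no ring; it places on the six-membered ring the two unsaturated arms whose metathesis in step 7 closes the five-membered ring. C-3a is controlled by the C-4 silyloxy group (cuprate attack anti to the γ-OTBS group), and C-7a by the new C-3a substituent (axial allylation of the enolate anti to the pseudo-axial alkenyl arm), so the two arms end trans-diequatorial with the methyl axial, which is the trans ring fusion of the target. The step needs 1,4- over 1,2-addition, C- over O-alkylation and trapping of 11 before the enolate equilibrates; the cuprate, the reactive allylic bromide with DMPU and the absence of a proton source should secure this, and the ketone left at C-7 is the handle for the bromide.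

Step 7
Reactants: 12 (2S,3S,4S)-2-allyl-4-(tert-butyldimethylsilyloxy)-3-(3,3-diethoxyprop-1-en-2-yl)-2-methylcyclohexan-1-one
Product: 13 (3aS,4S,7aS)-4-(tert-butyldimethylsilyloxy)-3-(diethoxymethyl)-7a-methyl-1,3a,4,5,6,7a-hexahydro-7H-inden-7-one
Conditions: second-generation Grubbs catalyst RuCl2(=CHPh)(H2IMes)(PCy3) (5 mol%), CH2Cl2, 40 °C
Reagents that add atoms: none
Why: Ring-closing metathesis of a terminal and a 1,1-disubstituted alkene held trans-diequatorial on the cyclohexanone should give the trans-fused cyclopentene and lock the ring fusion, since C-3a is not α to the ketone.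

Step 8
Reactants: 13 (3aS,4S,7aS)-4-(tert-butyldimethylsilyloxy)-3-(diethoxymethyl)-7a-methyl-1,3a,4,5,6,7a-hexahydro-7H-inden-7-one
Product: 15 (3aR,4S,7aS)-4-(tert-butyldimethylsilyloxy)-3-(diethoxymethyl)-7a-methyl-3a,4,5,7a-tetrahydro-1H-inden-7-yl trifluoromethanesulfonate, via potassium enolate 14 (not isolated)
Conditions: KN(SiMe3)2, THF, −78 °C; then PhNTf2, −78 to 0 °C
Reagents that add atoms: N-phenylbis(trifluoromethanesulfonimide), FC(F)(F)S(=O)(=O)N(c1ccccc1)S(=O)(=O)C(F)(F)F
Why: Enol triflate formation; only C-6 carries α-hydrogens because C-7a is quaternary, so the enolate is regiodefined.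

Step 9
Reactants: 15 (3aR,4S,7aS)-4-(tert-butyldimethylsilyloxy)-3-(diethoxymethyl)-7a-methyl-3a,4,5,7a-tetrahydro-1H-inden-7-yl trifluoromethanesulfonate
Product: 16 tert-butyl{[(3aS,4S,7aS)-7-bromo-3-(diethoxymethyl)-7a-methyl-3a,4,5,7a-tetrahydro-1H-inden-4-yl]oxy}dimethylsilane
Conditions: Ni(OAc)2·4H2O (10 mol%), 1,5-cyclooctadiene (20 mol%), Zn (20 mol%), LiBr, THF/DMA, 23 °C
Reagents that add atoms: lithium bromide, [Li+].[Br-]
Why: Nickel-catalysed exchange of an enol triflate for bromide under neutral conditions, which acetal, silyl ether and the second alkene should tolerate.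

Step 10
Reactants: 16 tert-butyl{[(3aS,4S,7aS)-7-bromo-3-(diethoxymethyl)-7a-methyl-3a,4,5,7a-tetrahydro-1H-inden-4-yl]oxy}dimethylsilane
Product: 17 tert-butyl{[(3aS,4S,7S,7aS)-7-bromo-3-(diethoxymethyl)-7a-methyloctahydro-1H-inden-4-yl]oxy}dimethylsilane (C-3 epimers, carried on together)
Conditions: Mn(dpm)3 (10 mol%), PhSiH3, t-BuOOH, i-PrOH, 23 °C
Reagents that add atoms: none
Why: Metal-hydride hydrogen-atom-transfer hydrogenation, a radical process known to reduce haloalkenes without loss of halogen; the α-bromo radical at C-7 should take its hydrogen axially, anti to the axial 7a-methyl, giving the equatorial (7S) bromide cis to that methyl, while the cyclopentene is reduced in the same pot and its C-3 outcome is corrected in step 11.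

Step 11
Reactants: 17 tert-butyl{[(3aS,4S,7S,7aS)-7-bromo-3-(diethoxymethyl)-7a-methyloctahydro-1H-inden-4-yl]oxy}dimethylsilane
Product: 18 (3R,3aS,4S,7S,7aS)-7-bromo-4-(tert-butyldimethylsilyloxy)-7a-methyloctahydro-1H-indene-3-carbaldehyde
Conditions: PPTS, acetone/H2O, 50 °C; then DBU (cat.), CH2Cl2, 23 °C
Reagents that add atoms: water, O
Why: Acetal hydrolysis followed by base equilibration of the α-stereocentre; the formyl group should settle trans to C-4 and anti to the angular methyl on the rigid trans-hydrindane, which is the C-3 configuration of the target.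

Step 12
Reactants: 19 tert-butyl acetoacetate; 20 prenyl bromide (1-bromo-3-methylbut-2-ene)
Product: 22 tert-butyl 7-methyl-3-oxooct-6-enoate, via dilithium dianion 21 (not isolated)
Conditions: LiN(i-Pr)2 (2.1 equiv), THF, 0 °C; then 20, 0 to 23 °C
Reagents that add atoms: none
Why: γ-Alkylation of an acetoacetate dianion, which reacts at the more basic terminal carbon with the allylic bromide.

Step 13
Reactants: 22 tert-butyl 7-methyl-3-oxooct-6-enoate
Product: 23 tert-butyl 3-bromo-2,2-dimethyl-6-oxocyclohexane-1-carboxylate (racemic)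
Conditions: Et2SBr·SbCl5Br (BDSB), MeNO2, −25 to 23 °C
Reagents that add atoms: bromodiethylsulfonium bromopentachloroantimonate, CC[S+](Br)CC.Br[Sb-](Cl)(Cl)(Cl)(Cl)Cl
Why: Bromonium-induced 6-endo cation–olefin cyclisation terminated by the enol carbon of the β-keto ester, which creates the neopentyl C–Br bond and the gem-dimethyl carbon together; the bromide stereocentre is formed as a racemate, and any tert-butyl ester cleaved by the acid set free converges in step 14.

Step 14
Reactants: 23 tert-butyl 3-bromo-2,2-dimethyl-6-oxocyclohexane-1-carboxylate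
Product: 24 rac-4-bromo-3,3-dimethylcyclohexan-1-one
Conditions: CF3CO2H, CH2Cl2, 23 °C; then toluene, 80 °C
Reagents that add atoms: none
Why: Acidolysis of the tert-butyl ester and decarboxylation of the β-keto acid under non-basic, non-nucleophilic conditions that should spare the secondary bromide.

Step 15
Reactants: 24 rac-4-bromo-3,3-dimethylcyclohexan-1-one
Product: 25 (S)-S-{[(1R,4S)-4-bromo-1-hydroxy-3,3-dimethylcyclohexyl]methyl}-N-methyl-S-phenylsulfoximine
Conditions: (S)-N,S-dimethyl-S-phenylsulfoximine, n-BuLi, THF, −78 °C; then 24; chromatographic separation of the two diastereomers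
Reagents that add atoms: (S)-N,S-dimethyl-S-phenylsulfoximine, C[S@@](=O)(=NC)c1ccccc1
Why: Sulfoximine resolution of a ketone: the lithiated enantiopure sulfoximine should add equatorially (the axial 3-methyl blocks the axial face), giving one separable adduct per ketone enantiomer; the adduct of the (S)-ketone, to be assigned by X-ray crystallography, is taken on.

Step 16
Reactants: 25 (S)-S-{[(1R,4S)-4-bromo-1-hydroxy-3,3-dimethylcyclohexyl]methyl}-N-methyl-S-phenylsulfoximine
Product: 26 (S)-4-bromo-3,3-dimethylcyclohexan-1-one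
Conditions: toluene, 110 °C
Reagents that add atoms: none
Why: Thermal retro-addition of the β-hydroxy sulfoximine releases the enantiopure ketone and the auxiliary without touching the bromide stereocentre.

Step 17
Reactants: 26 (S)-4-bromo-3,3-dimethylcyclohexan-1-one
Product: 28 (S)-4-bromo-5,5-dimethylcyclohex-1-en-1-yl trifluoromethanesulfonate, via lithium enolate 27 (not isolated)
Conditions: LiN(i-Pr)2, THF, −78 °C; then N-(5-chloro-2-pyridyl)bis(trifluoromethanesulfonimide), −78 °C
Reagents that add atoms: N-(5-chloropyridin-2-yl)bis(trifluoromethanesulfonimide), FC(F)(F)S(=O)(=O)N(c1ccc(Cl)cn1)S(=O)(=O)C(F)(F)F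
Why: Kinetic deprotonation should occur at the CH2 remote from the gem-dimethyl carbon (C-6′), and low-temperature O-triflation fixes the C-1′/C-6′ alkene before the enolate can displace the neopentyl bromide.

Step 18
Reactants: 18 (3R,3aS,4S,7S,7aS)-7-bromo-4-(tert-butyldimethylsilyloxy)-7a-methyloctahydro-1H-indene-3-carbaldehyde; 28 (S)-4-bromo-5,5-dimethylcyclohex-1-en-1-yl trifluoromethanesulfonate
Product: 30 [(3R,3aS,4S,7S,7aS)-7-bromo-4-(tert-butyldimethylsilyloxy)-7a-methyloctahydro-1H-inden-3-yl][(4S)-4-bromo-5,5-dimethylcyclohex-1-en-1-yl]methanol (both carbinol epimers), via alkenylchromium 29 (not isolated)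
Conditions: CrCl2 (excess), NiCl2 (cat.), DMF, 23 °C
Reagents that add atoms: none
Why: Nozaki–Hiyama–Kishi coupling, which tolerates secondary alkyl bromides and does not enolise the aldehyde; the new carbinol centre need not be controlled because it is destroyed in step 19.

Step 19
Reactants: 30 [(3R,3aS,4S,7S,7aS)-7-bromo-4-(tert-butyldimethylsilyloxy)-7a-methyloctahydro-1H-inden-3-yl][(4S)-4-bromo-5,5-dimethylcyclohex-1-en-1-yl]methanol
Product: 33 {[(3S,3aS,4S,7S,7aS)-7-bromo-3-{(E)-[(4S)-4-bromo-3,3-dimethylcyclohexylidene]methyl}-7a-methyloctahydro-1H-inden-4-yl]oxy}(tert-butyl)dimethylsilane, via sulfonylhydrazine 31 (not isolated), via allylic diazene 32 (not isolated)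
Conditions: 2-nitrobenzenesulfonylhydrazide, PPh3, diethyl azodicarboxylate, THF/N-methylmorpholine, −30 °C; then 23 °C
Reagents that add atoms: none
Why: Reductive 1,3-transposition of an allylic alcohol (Mitsunobu displacement, loss of sulfinic acid, retro-ene loss of N2 from the allylic diazene): in the early, reactant-like transition state the carbinol hydrogen should eclipse the C-2′ methylene to avoid A(1,2) strain with the hydrindanyl group, which then lies on the side of the vinylic C-6′–H, so hydrogen is delivered to C-6′ and the hydrindane ends cis to C-6′ (E), with both carbinol epimers expected to converge.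

Step 20
Reactants: 33 {[(3S,3aS,4S,7S,7aS)-7-bromo-3-{(E)-[(4S)-4-bromo-3,3-dimethylcyclohexylidene]methyl}-7a-methyloctahydro-1H-inden-4-yl]oxy}(tert-butyl)dimethylsilane
Product: 34 (3S,3aS,4S,7S,7aS)-7-bromo-3-{(E)-[(4S)-4-bromo-3,3-dimethylcyclohexylidene]methyl}-7a-methyloctahydro-1H-inden-4-ol
Conditions: HF·pyridine, THF/pyridine, 0 to 23 °C
Reagents that add atoms: none
Why: Buffered fluoride desilylation, chosen over basic fluoride to avoid elimination of the secondary bromides.

Step 21
Reactants: 34 (3S,3aS,4S,7S,7aS)-7-bromo-3-{(E)-[(4S)-4-bromo-3,3-dimethylcyclohexylidene]methyl}-7a-methyloctahydro-1H-inden-4-ol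
Product: 35 (3S,3aS,7S,7aS)-7-bromo-3-{(E)-[(4S)-4-bromo-3,3-dimethylcyclohexylidene]methyl}-7a-methyloctahydro-4H-inden-4-one
Conditions: Dess–Martin periodinane, NaHCO3, CH2Cl2, 0 to 23 °C
Reagents that add atoms: none
Why: Buffered Dess–Martin oxidation should give the ketone without epimerising C-3a, whose trans configuration is in any case favoured by the C-3 substituent lying trans to C-4.

Step 22
Reactants: 35 (3S,3aS,7S,7aS)-7-bromo-3-{(E)-[(4S)-4-bromo-3,3-dimethylcyclohexylidene]methyl}-7a-methyloctahydro-4H-inden-4-one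
Product: 36 (3S,3aS,4R,7S,7aS)-7-bromo-3-{(E)-[(4S)-4-bromo-3,3-dimethylcyclohexylidene]methyl}-4,7a-dimethyloctahydro-1H-inden-4-ol (CNP0119865.1)
Conditions: MeMgBr, CeCl3 (dried), THF, −78 °C
Reagents that add atoms: methylmagnesium bromide, C[Mg]Br
Why: Organocerium 1,2-addition, which is non-basic and should not enolise C-3a; the axial 7a-methyl is 1,3-diaxial to the axial trajectory at C-4, so the methyl should enter equatorially and leave the hydroxyl axial, cis to the angular methyl, which is the (4R) configuration.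

**Compound list**

1 | 1,4-dioxaspiro[4.5]dec-6-en-8-one | O=C1C=CC2(CC1)OCCO2 | starting material
2 | (S)-1,4-dioxaspiro[4.5]dec-6-en-8-ol | C1=C[C@@H](O)CCC12OCCO2 | intermediate
3 | (S)-8-(tert-butyldimethylsilyloxy)-1,4-dioxaspiro[4.5]dec-6-ene | C1=C[C@@H](O[Si](C)(C)C(C)(C)C)CCC12OCCO2 | intermediate
4 | (S)-4-(tert-butyldimethylsilyloxy)cyclohex-2-en-1-one | O=C1C=C[C@@H](O[Si](C)(C)C(C)(C)C)CC1 | intermediate
5 | (S)-4-(tert-butyldimethylsilyloxy)-2-iodocyclohex-2-en-1-one | O=C1C(I)=C[C@@H](O[Si](C)(C)C(C)(C)C)CC1 | intermediate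
6 | (S)-4-(tert-butyldimethylsilyloxy)-2-methylcyclohex-2-en-1-one | O=C1C(C)=C[C@@H](O[Si](C)(C)C(C)(C)C)CC1 | intermediate
7 | 2-bromo-3,3-diethoxyprop-1-ene | C=C(Br)C(OCC)OCC | starting material
8 | allyl bromide | C=CCBr | starting material
9 | (3,3-diethoxyprop-1-en-2-yl)lithium (not isolated) | [Li]C(=C)C(OCC)OCC | intermediate
10 | lithium bis(3,3-diethoxyprop-1-en-2-yl)cuprate (not isolated) | [Li+].C=C([Cu-]C(=C)C(OCC)OCC)C(OCC)OCC | intermediate
11 | lithium (3R,4S)-4-(tert-butyldimethylsilyloxy)-3-(3,3-diethoxyprop-1-en-2-yl)-2-methylcyclohex-1-en-1-olate (not isolated) | C=C(C(OCC)OCC)[C@@H]1[C@@H](O[Si](C)(C)C(C)(C)C)CCC(O[Li])=C1C | intermediate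
12 | (2S,3S,4S)-2-allyl-4-(tert-butyldimethylsilyloxy)-3-(3,3-diethoxyprop-1-en-2-yl)-2-methylcyclohexan-1-one | C=C(C(OCC)OCC)[C@@H]1[C@@H](O[Si](C)(C)C(C)(C)C)CCC(=O)[C@@]1(C)CC=C | intermediate
13 | (3aS,4S,7aS)-4-(tert-butyldimethylsilyloxy)-3-(diethoxymethyl)-7a-methyl-1,3a,4,5,6,7a-hexahydro-7H-inden-7-one | CCOC(OCC)C1=CC[C@]2(C)C(=O)CC[C@H](O[Si](C)(C)C(C)(C)C)[C@@H]12 | intermediate
14 | potassium (3aR,4S,7aS)-4-(tert-butyldimethylsilyloxy)-3-(diethoxymethyl)-7a-methyl-3a,4,5,7a-tetrahydro-1H-inden-7-olate (not isolated) | CCOC(OCC)C1=CC[C@]2(C)C(O[K])=CC[C@H](O[Si](C)(C)C(C)(C)C)[C@@H]12 | intermediate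
15 | (3aR,4S,7aS)-4-(tert-butyldimethylsilyloxy)-3-(diethoxymethyl)-7a-methyl-3a,4,5,7a-tetrahydro-1H-inden-7-yl trifluoromethanesulfonate | CCOC(OCC)C1=CC[C@]2(C)C(OS(=O)(=O)C(F)(F)F)=CC[C@H](O[Si](C)(C)C(C)(C)C)[C@@H]12 | intermediate
16 | tert-butyl{[(3aS,4S,7aS)-7-bromo-3-(diethoxymethyl)-7a-methyl-3a,4,5,7a-tetrahydro-1H-inden-4-yl]oxy}dimethylsilane | CCOC(OCC)C1=CC[C@]2(C)C(Br)=CC[C@H](O[Si](C)(C)C(C)(C)C)[C@@H]12 | intermediate
17 | tert-butyl{[(3aS,4S,7S,7aS)-7-bromo-3-(diethoxymethyl)-7a-methyloctahydro-1H-inden-4-yl]oxy}dimethylsilane (C-3 epimers, C-3 left open in the SMILES) | CCOC(OCC)C1CC[C@]2(C)[C@@H](Br)CC[C@H](O[Si](C)(C)C(C)(C)C)[C@@H]12 | intermediate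
18 | (3R,3aS,4S,7S,7aS)-7-bromo-4-(tert-butyldimethylsilyloxy)-7a-methyloctahydro-1H-indene-3-carbaldehyde | O=C[C@@H]1CC[C@]2(C)[C@@H](Br)CC[C@H](O[Si](C)(C)C(C)(C)C)[C@@H]12 | intermediate
19 | tert-butyl acetoacetate | CC(=O)CC(=O)OC(C)(C)C | starting material
20 | prenyl bromide (1-bromo-3-methylbut-2-ene) | CC(C)=CCBr | starting material
21 | dilithium dianion of tert-butyl acetoacetate (not isolated) | [Li+].[Li+].C=C([O-])C=C([O-])OC(C)(C)C | intermediate
22 | tert-butyl 7-methyl-3-oxooct-6-enoate | CC(C)=CCCC(=O)CC(=O)OC(C)(C)C | intermediate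
23 | tert-butyl 3-bromo-2,2-dimethyl-6-oxocyclohexane-1-carboxylate (racemic) | CC(C)(C)OC(=O)C1C(=O)CCC(Br)C1(C)C | intermediate
24 | rac-4-bromo-3,3-dimethylcyclohexan-1-one | CC1(C)CC(=O)CCC1Br | intermediate
25 | (S)-S-{[(1R,4S)-4-bromo-1-hydroxy-3,3-dimethylcyclohexyl]methyl}-N-methyl-S-phenylsulfoximine | O[C@]1(C[S@@](=O)(=NC)c2ccccc2)CC[C@H](Br)C(C)(C)C1 | intermediate
26 | (S)-4-bromo-3,3-dimethylcyclohexan-1-one | CC1(C)CC(=O)CC[C@@H]1Br | intermediate
27 | lithium (S)-4-bromo-5,5-dimethylcyclohex-1-en-1-olate (not isolated) | CC1(C)CC(O[Li])=CC[C@@H]1Br | intermediate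
28 | (S)-4-bromo-5,5-dimethylcyclohex-1-en-1-yl trifluoromethanesulfonate | CC1(C)CC(OS(=O)(=O)C(F)(F)F)=CC[C@@H]1Br | intermediate
29 | [(S)-4-bromo-5,5-dimethylcyclohex-1-en-1-yl]chromium dichloride (not isolated) | CC1(C)CC([Cr](Cl)Cl)=CC[C@@H]1Br | intermediate
30 | [(3R,3aS,4S,7S,7aS)-7-bromo-4-(tert-butyldimethylsilyloxy)-7a-methyloctahydro-1H-inden-3-yl][(4S)-4-bromo-5,5-dimethylcyclohex-1-en-1-yl]methanol (carbinol epimers, carbinol left open) | OC([C@@H]1CC[C@]2(C)[C@@H](Br)CC[C@H](O[Si](C)(C)C(C)(C)C)[C@@H]12)C3=CC[C@H](Br)C(C)(C)C3 | intermediate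
31 | N-alkyl-N-(2-nitrophenylsulfonyl)hydrazine from 30 (not isolated) | NN(C([C@@H]1CC[C@]2(C)[C@@H](Br)CC[C@H](O[Si](C)(C)C(C)(C)C)[C@@H]12)C3=CC[C@H](Br)C(C)(C)C3)S(=O)(=O)c4ccccc4[N+](=O)[O-] | intermediate
32 | allylic diazene from 31 (not isolated) | N=NC([C@@H]1CC[C@]2(C)[C@@H](Br)CC[C@H](O[Si](C)(C)C(C)(C)C)[C@@H]12)C3=CC[C@H](Br)C(C)(C)C3 | intermediate
33 | {[(3S,3aS,4S,7S,7aS)-7-bromo-3-{(E)-[(4S)-4-bromo-3,3-dimethylcyclohexylidene]methyl}-7a-methyloctahydro-1H-inden-4-yl]oxy}(tert-butyl)dimethylsilane | CC1(C)C/C(=C/[C@@H]2CC[C@]3(C)[C@@H](Br)CC[C@H](O[Si](C)(C)C(C)(C)C)[C@@H]23)CC[C@@H]1Br | intermediate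
34 | (3S,3aS,4S,7S,7aS)-7-bromo-3-{(E)-[(4S)-4-bromo-3,3-dimethylcyclohexylidene]methyl}-7a-methyloctahydro-1H-inden-4-ol | CC1(C)C/C(=C/[C@@H]2CC[C@]3(C)[C@@H](Br)CC[C@H](O)[C@@H]23)CC[C@@H]1Br | intermediate
35 | (3S,3aS,7S,7aS)-7-bromo-3-{(E)-[(4S)-4-bromo-3,3-dimethylcyclohexylidene]methyl}-7a-methyloctahydro-4H-inden-4-one | CC1(C)C/C(=C/[C@@H]2CC[C@]3(C)[C@@H](Br)CCC(=O)[C@@H]23)CC[C@@H]1Br | intermediate
36 | (3S,3aS,4R,7S,7aS)-7-bromo-3-{(E)-[(4S)-4-bromo-3,3-dimethylcyclohexylidene]methyl}-4,7a-dimethyloctahydro-1H-inden-4-ol | CC1(C)C/C(=C/[C@@H]2CC[C@]3(C)[C@@H](Br)CC[C@@](C)(O)[C@@H]23)CC[C@@H]1Br | target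

**Step count**

Total steps: 22. Longest linear sequence: 16 steps (steps 1 to 11, then 18 to 22); the ring A branch (steps 12 to 17) joins at step 18.

**Steps most likely to fail**

1. Step 19. The Mitsunobu displacement may stall at the hindered secondary allylic carbinol, and the retro-ene loss of N2 may lose geometric control if the hydrindanyl group takes the position next to the C-2′ methylene instead of the vinylic side. Fallback (stereospecific Horner–Wittig route with separation of adducts): setting out from 18, NaBH4 in MeOH should give the primary alcohol [(3R,3aS,4S,7S,7aS)-7-bromo-4-(tert-butyldimethylsilyloxy)-7a-methyloctahydro-1H-inden-3-yl]methanol F1; I2, PPh3 and imidazole should give the iodide F2; alkylation of Ph2P(O)H (deprotonated with KN(SiMe3)2) should give the diphenylphosphine oxide F3. Its lithio derivative (n-BuLi, THF, −78 °C) should add equatorially to ketone 26 to give two β-hydroxy phosphine oxides, from which the diastereomer F4 with the correct relative configuration at the phosphorus-bearing carbon is separated by chromatography. NaH in DMF should then effect stereospecific syn-elimination, coming back to the route at 33.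

2. Step 10. The α-bromo radical pathway may be bypassed by hydrogen-atom addition at C-7 followed by loss of a bromine atom (net hydrodebromination), or hydrogen may be delivered to C-7 from the face of the angular methyl. Fallback (SN2 inversion in place of radical hydrogenation): setting out from 13, hydrogenation (H2, Pd/C, EtOAc) should give the saturated ketone F5; LiBH(s-Bu)3 in THF at −78 °C should attack equatorially to give the axial C-7 alcohol F6; Appel bromination (CBr4, PPh3, CH2Cl2) with inversion comes back to the route at 17.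

3. Step 13. The bromonium ion may be captured by the enol oxygen (giving a dihydropyran) or the reagent may brominate the active methylene instead of triggering carbocyclisation. Fallback (mercury-induced cyclisation, then bromine for mercury): setting out from 22, Hg(OTf)2 in MeNO2 followed by aqueous NaBr should give the C-cyclised organomercurial tert-butyl 3-(bromomercurio)-2,2-dimethyl-6-oxocyclohexane-1-carboxylate F7; brominative demercuration (Br2, LiBr, pyridine, O2) comes back to the route at 23.

**Further compounds**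

F1 | step 19 | [(3R,3aS,4S,7S,7aS)-7-bromo-4-(tert-butyldimethylsilyloxy)-7a-methyloctahydro-1H-inden-3-yl]methanol | OC[C@@H]1CC[C@]2(C)[C@@H](Br)CC[C@H](O[Si](C)(C)C(C)(C)C)[C@@H]12
F2 | step 19 | {[(3R,3aS,4S,7S,7aS)-7-bromo-3-(iodomethyl)-7a-methyloctahydro-1H-inden-4-yl]oxy}(tert-butyl)dimethylsilane | IC[C@@H]1CC[C@]2(C)[C@@H](Br)CC[C@H](O[Si](C)(C)C(C)(C)C)[C@@H]12
F3 | step 19 | {[(3R,3aS,4S,7S,7aS)-7-bromo-4-(tert-butyldimethylsilyloxy)-7a-methyloctahydro-1H-inden-3-yl]methyl}diphenylphosphine oxide | O=P(C[C@@H]1CC[C@]2(C)[C@@H](Br)CC[C@H](O[Si](C)(C)C(C)(C)C)[C@@H]12)(c3ccccc3)c4ccccc4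
F4 | step 19 | {(R)-[(1R,4S)-4-bromo-1-hydroxy-3,3-dimethylcyclohexyl][(3R,3aS,4S,7S,7aS)-7-bromo-4-(tert-butyldimethylsilyloxy)-7a-methyloctahydro-1H-inden-3-yl]methyl}diphenylphosphine oxide | O=P(c1ccccc1)(c2ccccc2)[C@H]([C@@H]3CC[C@]4(C)[C@@H](Br)CC[C@H](O[Si](C)(C)C(C)(C)C)[C@@H]34)[C@@]5(O)CC[C@H](Br)C(C)(C)C5
F5 | step 10 | (3aS,4S,7aS)-4-(tert-butyldimethylsilyloxy)-3-(diethoxymethyl)-7a-methyloctahydro-7H-inden-7-one (C-3 epimers) | CCOC(OCC)C1CC[C@]2(C)C(=O)CC[C@H](O[Si](C)(C)C(C)(C)C)[C@@H]12
F6 | step 10 | (3aS,4S,7R,7aS)-4-(tert-butyldimethylsilyloxy)-3-(diethoxymethyl)-7a-methyloctahydro-1H-inden-7-ol (C-3 epimers) | CCOC(OCC)C1CC[C@]2(C)[C@H](O)CC[C@H](O[Si](C)(C)C(C)(C)C)[C@@H]12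
F7 | step 13 | tert-butyl 3-(bromomercurio)-2,2-dimethyl-6-oxocyclohexane-1-carboxylate (racemic) | CC(C)(C)OC(=O)C1C(=O)CCC([Hg]Br)C1(C)C
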